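The trans-2,3-disubstituted dioxane ring (O1–C2–C3–O4, fused to flavone ring B) is not cut at its two sp3 C–O bonds into catechol plus C6–C3 unit. Instead C2, together with its CH2OH carbon, is excised. This leaves a racemic 2-aryl-1,3-benzodioxole, the plain acetal of O-benzylvanillin and methyl 3-O-methylgallate. The key step re-inserts C2 as the enolate carbon of a chiral bromoacetyl imide. Acetal ionisation, C2–C3 bond formation and C2–O1 closure expand the five-membered ring to the dioxane and set both stereocentres. It exploits O1 on C8a, flanked by C8–OMe and para to the C6 carbonyl carbon, as the preferred leaving oxygen. The flavone is then built on the C6 ester.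

Key step: step 4

Remark: dioxane atoms are numbered as in 2,3-dihydro-1,4-benzodioxine. O1 sits on C8a next to C8–OMe, C2 bears CH2OH, C3 bears the aryl group, O4 sits on C4a, and the flavone sits on C6. The target is (2R,3R), trans.
Remark: metal enolates, alkoxides and ion pairs formed directly from a numbered compound are treated as forms of that compound and carry no number of their own.

Step 1
Reactants: 1 4-(benzyloxy)-3-methoxybenzaldehyde
Product: 2 1-(benzyloxy)-4-(dimethoxymethyl)-2-methoxybenzene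
Conditions: HC(OMe)3, p-TsOH·H2O (cat.), MeOH, rt; Et3N quench
Reagents that add atoms: trimethyl orthoformate, COC(OC)OC
Why: Acid-catalysed acetalisation with an orthoester as water scavenger is routine for electron-rich benzaldehydes and creates no stereocentre.

Step 2
Reactants: 2 1-(benzyloxy)-4-(dimethoxymethyl)-2-methoxybenzene; 3 methyl 3,4-dihydroxy-5-methoxybenzoate
Product: 4 methyl 2-[4-(benzyloxy)-3-methoxyphenyl]-7-methoxy-1,3-benzodioxole-5-carboxylate (racemic at the acetal carbon)
Conditions: PPTS (cat.), toluene, reflux, 4 Å MS in a Soxhlet head (removal of MeOH)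
Reagents that add atoms: none
Why: Acid-catalysed transacetalisation driven by removal of methanol should close the five-membered benzodioxole through the aryl-stabilised oxocarbenium ion, and the acetal stereocentre forms racemic and is erased in step 4.

Step 3
Reactants: 5 (4S)-4-benzyl-1,3-oxazolidin-2-one; 6 bromoacetyl bromide
Product: 7 (4S)-4-benzyl-3-(bromoacetyl)-1,3-oxazolidin-2-one
Conditions: n-BuLi, THF, −78 °C; then 6, −78 → 0 °C
Reagents that add atoms: none
Why: N-Acylation of a lithiated oxazolidinone with an acid halide is standard and leaves the C4 stereocentre of the auxiliary untouched.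

Step 4
Reactants: 4 methyl 2-[4-(benzyloxy)-3-methoxyphenyl]-7-methoxy-1,3-benzodioxole-5-carboxylate; 7 (4S)-4-benzyl-3-(bromoacetyl)-1,3-oxazolidin-2-one
Product: 9 methyl (2S,3R)-2-{[(4S)-4-benzyl-2-oxo-1,3-oxazolidin-3-yl]carbonyl}-3-[4-(benzyloxy)-3-methoxyphenyl]-8-methoxy-2,3-dihydro-1,4-benzodioxine-6-carboxylate, via bromo adduct 8 (not isolated)
Conditions: 7, TiCl4, i-Pr2NEt, CH2Cl2, −78 °C; then 4, TiCl4, −78 → −40 °C; aq NH4Cl work-up; crude 8, K2CO3, MeCN, 0 °C → rt
Reagents that add atoms: none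
Why: Proposed new method: TiCl4 chelated by O1 and the neighbouring OMe oxygen of 4 ionises the acetal C–O1 bond, the aryl-stabilised oxocarbenium ion that remains on the other oxygen (O4 of 9) is attacked at carbon by the chelated Z titanium enolate of 7 to give 8, and K2CO3 then deprotonates only the liberated phenol, which displaces bromide to give 9. The closest known reaction types are the SN1-type addition of titanium enolates of chiral N-acyl oxazolidinones and thiazolidinethiones to acetals, the invertive SN2 displacement of α-bromo-β-oxy imides and the Williamson closure of catechols on α-bromo esters, whereas their union into a one-carbon ring expansion of a catechol acetal has not been shown. The dioxane ring closes in a 6-exo-tet SN2 mode at the α-bromo imide carbon. C2 is controlled by the auxiliary, whose benzyl group shields one face of the chelated enolate so that the bromide carbon of 8 is (R) and inversion makes it (2S) in 9. C3 is set in the same C–C bond formation by an open antiperiplanar transition state that should favour the anti bromo/aryloxy adduct, anti addition followed by inversion equals the trans dioxane, the stereocentre of racemic 4 is erased on ionisation, and a minor cis isomer is a diastereomer that chromatography removes. The step needs regioselective ionisation, secured by chelation to the middle oxygen of the 1,2,3-trioxygenated ring and by the para ester that makes the O1 phenoxide the better nucleofuge and the poorer cation donor, and it needs substitution to outrun E1cB loss of the β-aryloxide, secured by the wide pKa gap between the phenol and the α-proton.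

Step 5
Reactants: 9 methyl (2S,3R)-2-{[(4S)-4-benzyl-2-oxo-1,3-oxazolidin-3-yl]carbonyl}-3-[4-(benzyloxy)-3-methoxyphenyl]-8-methoxy-2,3-dihydro-1,4-benzodioxine-6-carboxylate
Product: 10 methyl (2R,3R)-3-[4-(benzyloxy)-3-methoxyphenyl]-2-(hydroxymethyl)-8-methoxy-2,3-dihydro-1,4-benzodioxine-6-carboxylate
Conditions: NaBH4, THF/H2O (4:1), 0 °C → rt
Reagents that add atoms: none
Why: Reductive cleavage of an N-acyl oxazolidinone by borohydride should reduce the activated α-aryloxy imide carbonyl to CH2OH while the conjugated aryl methyl ester stays intact, with no bond to C2 or C3 broken (the C2 descriptor changes from S to R only through the priority change).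

Step 6
Reactants: 10 methyl (2R,3R)-3-[4-(benzyloxy)-3-methoxyphenyl]-2-(hydroxymethyl)-8-methoxy-2,3-dihydro-1,4-benzodioxine-6-carboxylate
Product: 11 methyl (2R,3R)-3-[4-(benzyloxy)-3-methoxyphenyl]-2-[(benzyloxy)methyl]-8-methoxy-2,3-dihydro-1,4-benzodioxine-6-carboxylate
Conditions: NaH, BnBr, TBAI (cat.), DMF, 0 °C → rt
Reagents that add atoms: benzyl bromide, BrCc1ccccc1
Why: Williamson ether synthesis on the only free hydroxyl group masks it for the strongly basic Claisen step, and the dioxane now has no acidic proton that could epimerise.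

Step 7
Reactants: 12 1-(2,4,6-trihydroxyphenyl)ethanone
Product: 13 1-[2,4-bis(benzyloxy)-6-hydroxyphenyl]ethanone
Conditions: BnBr (2.1 equiv), K2CO3, acetone, reflux
Reagents that add atoms: benzyl bromide, BrCc1ccccc1
Why: Williamson ether synthesis should stop at the dibenzyl ether because the remaining ortho hydroxyl group is deactivated by its hydrogen bond to the ketone.

Step 8
Reactants: 11 methyl (2R,3R)-3-[4-(benzyloxy)-3-methoxyphenyl]-2-[(benzyloxy)methyl]-8-methoxy-2,3-dihydro-1,4-benzodioxine-6-carboxylate; 13 1-[2,4-bis(benzyloxy)-6-hydroxyphenyl]ethanone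
Product: 15 5,7-bis(benzyloxy)-2-{(2R,3R)-3-[4-(benzyloxy)-3-methoxyphenyl]-2-[(benzyloxy)methyl]-8-methoxy-2,3-dihydro-1,4-benzodioxin-6-yl}-4H-chromen-4-one, via diketone 14 (not isolated)
Conditions: 13, LiHMDS (4 equiv), THF, −78 → 0 °C; then 11, 0 → 60 °C; 1 M HCl work-up; crude 14, p-TsOH·H2O (cat.), toluene, 80 °C
Reagents that add atoms: none
Why: Crossed Claisen condensation of the phenoxide-enolate dianion of 13 with the non-enolisable ester 11 should give 1,3-diketone 14, whose free phenol closes the pyranone by acid-catalysed cyclodehydration as in the classical flavone synthesis, while C2 and C3 carry no acidic proton.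

Step 9
Reactants: 15 5,7-bis(benzyloxy)-2-{(2R,3R)-3-[4-(benzyloxy)-3-methoxyphenyl]-2-[(benzyloxy)methyl]-8-methoxy-2,3-dihydro-1,4-benzodioxin-6-yl}-4H-chromen-4-one
Product: 16 5'-methoxyhydnocarpin, 5,7-dihydroxy-2-[(2R,3R)-3-(4-hydroxy-3-methoxyphenyl)-2-(hydroxymethyl)-8-methoxy-2,3-dihydro-1,4-benzodioxin-6-yl]-4H-chromen-4-one
Conditions: H2 (1 atm), 10% Pd/C, THF/MeOH, rt, stopped at full debenzylation
Reagents that add atoms: none
Why: Catalytic hydrogenolysis should remove all four O-benzyl groups faster than it attacks the hindered cyclic benzylic C3–O4 bond (which behaves like the C2–O bond of 2-arylchromans under such debenzylation) or the vinylogous-ester C=C of the chromone, so both stereocentres persist.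

Compound list
1 | 4-(benzyloxy)-3-methoxybenzaldehyde (O-benzylvanillin) | COc1cc(C=O)ccc1OCc1ccccc1 | starting material
2 | 1-(benzyloxy)-4-(dimethoxymethyl)-2-methoxybenzene | COc1cc(C(OC)OC)ccc1OCc1ccccc1 | intermediate
3 | methyl 3,4-dihydroxy-5-methoxybenzoate (methyl 3-O-methylgallate) | COC(=O)c1cc(O)c(O)c(OC)c1 | starting material
4 | methyl 2-[4-(benzyloxy)-3-methoxyphenyl]-7-methoxy-1,3-benzodioxole-5-carboxylate (racemic) | COC(=O)c1cc(OC)c2OC(Oc2c1)c1ccc(OCc2ccccc2)c(OC)c1 | intermediate
5 | (4S)-4-benzyl-1,3-oxazolidin-2-one | O=C1N[C@@H](Cc2ccccc2)CO1 | starting material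
6 | bromoacetyl bromide | BrCC(Br)=O | starting material
7 | (4S)-4-benzyl-3-(bromoacetyl)-1,3-oxazolidin-2-one | BrCC(=O)N1[C@@H](Cc2ccccc2)COC1=O | intermediate
8 | methyl 3-{(1R,2R)-3-[(4S)-4-benzyl-2-oxo-1,3-oxazolidin-3-yl]-1-[4-(benzyloxy)-3-methoxyphenyl]-2-bromo-3-oxopropoxy}-4-hydroxy-5-methoxybenzoate (bromo adduct, not isolated) | O=C(N1[C@@H](Cc2ccccc2)COC1=O)[C@H](Br)[C@H](Oc1cc(C(=O)OC)cc(OC)c1O)c1ccc(OCc2ccccc2)c(OC)c1 | intermediate
9 | methyl (2S,3R)-2-{[(4S)-4-benzyl-2-oxo-1,3-oxazolidin-3-yl]carbonyl}-3-[4-(benzyloxy)-3-methoxyphenyl]-8-methoxy-2,3-dihydro-1,4-benzodioxine-6-carboxylate | O=C(N1[C@@H](Cc2ccccc2)COC1=O)[C@H]1Oc2c(OC)cc(C(=O)OC)cc2O[C@@H]1c1ccc(OCc2ccccc2)c(OC)c1 | intermediate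
10 | methyl (2R,3R)-3-[4-(benzyloxy)-3-methoxyphenyl]-2-(hydroxymethyl)-8-methoxy-2,3-dihydro-1,4-benzodioxine-6-carboxylate | OC[C@H]1Oc2c(OC)cc(C(=O)OC)cc2O[C@@H]1c1ccc(OCc2ccccc2)c(OC)c1 | intermediate
11 | methyl (2R,3R)-3-[4-(benzyloxy)-3-methoxyphenyl]-2-[(benzyloxy)methyl]-8-methoxy-2,3-dihydro-1,4-benzodioxine-6-carboxylate | c1ccccc1COC[C@H]1Oc2c(OC)cc(C(=O)OC)cc2O[C@@H]1c1ccc(OCc2ccccc2)c(OC)c1 | intermediate
12 | 1-(2,4,6-trihydroxyphenyl)ethanone (phloroacetophenone) | CC(=O)c1c(O)cc(O)cc1O | starting material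
13 | 1-[2,4-bis(benzyloxy)-6-hydroxyphenyl]ethanone | CC(=O)c1c(O)cc(OCc2ccccc2)cc1OCc1ccccc1 | intermediate
14 | 1-[2,4-bis(benzyloxy)-6-hydroxyphenyl]-3-{(2R,3R)-3-[4-(benzyloxy)-3-methoxyphenyl]-2-[(benzyloxy)methyl]-8-methoxy-2,3-dihydro-1,4-benzodioxin-6-yl}propane-1,3-dione (diketone, not isolated) | c1ccccc1COC[C@H]1Oc2c(OC)cc(C(=O)CC(=O)c3c(O)cc(OCc4ccccc4)cc3OCc3ccccc3)cc2O[C@@H]1c1ccc(OCc2ccccc2)c(OC)c1 | intermediate
15 | 5,7-bis(benzyloxy)-2-{(2R,3R)-3-[4-(benzyloxy)-3-methoxyphenyl]-2-[(benzyloxy)methyl]-8-methoxy-2,3-dihydro-1,4-benzodioxin-6-yl}-4H-chromen-4-one | c1ccccc1COC[C@H]1Oc2c(OC)cc(-c3cc(=O)c4c(OCc5ccccc5)cc(OCc5ccccc5)cc4o3)cc2O[C@@H]1c1ccc(OCc2ccccc2)c(OC)c1 | intermediate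
16 | 5'-methoxyhydnocarpin | COc1cc([C@H]2Oc3cc(-c4cc(=O)c5c(O)cc(O)cc5o4)cc(OC)c3O[C@@H]2CO)ccc1O | target

Total step count: 9. Longest linear sequence: 7 steps (1, 2, 4, 5, 6, 8, 9).

Steps most likely to fail

Step 4 (labelled step).
- **What may go wrong:** unselective ionisation of the two acetal C–O bonds, weak facial discrimination at the oxocarbenium carbon, or β-elimination of the aryloxide before the ring closes.
- **Fallback (known chemistry: biomimetic radical coupling plus classical resolution):** it sets out from 3 and comes back at 10.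
- Catechol 3 and commercial (E)-coniferyl alcohol are oxidised with Ag2CO3 in benzene/acetone. The sequence is phenoxy radical coupling at the side-chain β-carbon, then closure of the quinone methide by the neighbouring hydroxyl group. This should give racemic trans methyl 3-(4-hydroxy-3-methoxyphenyl)-2-(hydroxymethyl)-8-methoxy-2,3-dihydro-1,4-benzodioxine-6-carboxylate F1.
- Selective benzylation of the phenol (BnBr, K2CO3, acetone) gives the racemate of alcohol 10 F2.
- Esterification with commercial (S)-O-methylmandelic acid (DCC, DMAP, CH2Cl2) gives the (2R,3R) O-methylmandelate ester F3 and the (2S,3S) O-methylmandelate ester F4, which are separated by chromatography.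
- Methanolysis of the former (K2CO3, MeOH) returns 10.

Step 8.
- **What may go wrong:** sluggish C-acylation of the hindered enolate by the electron-rich ester, or acid-induced opening of the benzylic ether during cyclodehydration.
- **Fallback (chalcone oxidation in place of diketone cyclodehydration):** it sets out from 11 and 13 and comes back at 15.
- DIBAL-H (CH2Cl2, −78 → 0 °C) reduces 11 to the 6-hydroxymethyl benzodioxane F5.
- MnO2 (CH2Cl2, rt) oxidises it to the 6-carbaldehyde F6.
- Claisen–Schmidt condensation with 13 (KOH, EtOH, rt) gives the (E)-2'-hydroxychalcone F7.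
- Oxidative cyclisation with I2 (cat.) in DMSO at 120 °C gives 15.

Step 2.
- **What may go wrong:** an unfavourable transacetalisation equilibrium with the electron-poor catechol, or C-alkylation of an arene by the stabilised cation.
- **Fallback (oxidative C–H acetalisation in place of acetal exchange):** it sets out from 1 and 3 and comes back at 4.
- NaBH4 (MeOH, 0 °C) reduces 1 to [4-(benzyloxy)-3-methoxyphenyl]methanol F8.
- A Mitsunobu reaction with 3 (PPh3, DIAD, THF), which should engage the more acidic 4-OH, gives methyl 4-{[4-(benzyloxy)-3-methoxybenzyl]oxy}-3-hydroxy-5-methoxybenzoate F9. The isomeric mono-ether would converge on the same acetal.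
- DDQ (4 Å MS, CH2Cl2, rt) abstracts hydride from the electron-rich benzylic CH2, and the neighbouring phenol captures the cation to give 4.

Further compounds
F1 | step 4 | racemic trans methyl 3-(4-hydroxy-3-methoxyphenyl)-2-(hydroxymethyl)-8-methoxy-2,3-dihydro-1,4-benzodioxine-6-carboxylate (one enantiomer drawn) | OC[C@H]1Oc2c(OC)cc(C(=O)OC)cc2O[C@@H]1c1ccc(O)c(OC)c1
F2 | step 4 | racemic trans methyl 3-[4-(benzyloxy)-3-methoxyphenyl]-2-(hydroxymethyl)-8-methoxy-2,3-dihydro-1,4-benzodioxine-6-carboxylate (racemate of 10, one enantiomer drawn) | OC[C@H]1Oc2c(OC)cc(C(=O)OC)cc2O[C@@H]1c1ccc(OCc2ccccc2)c(OC)c1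
F3 | step 4 | methyl (2R,3R)-3-[4-(benzyloxy)-3-methoxyphenyl]-8-methoxy-2-({[(2S)-2-methoxy-2-phenylacetyl]oxy}methyl)-2,3-dihydro-1,4-benzodioxine-6-carboxylate | CO[C@H](C(=O)OC[C@H]1Oc2c(OC)cc(C(=O)OC)cc2O[C@@H]1c1ccc(OCc2ccccc2)c(OC)c1)c1ccccc1
F4 | step 4 | methyl (2S,3S)-3-[4-(benzyloxy)-3-methoxyphenyl]-8-methoxy-2-({[(2S)-2-methoxy-2-phenylacetyl]oxy}methyl)-2,3-dihydro-1,4-benzodioxine-6-carboxylate | CO[C@H](C(=O)OC[C@@H]1Oc2c(OC)cc(C(=O)OC)cc2O[C@H]1c1ccc(OCc2ccccc2)c(OC)c1)c1ccccc1
F5 | step 8 | {(2R,3R)-3-[4-(benzyloxy)-3-methoxyphenyl]-2-[(benzyloxy)methyl]-8-methoxy-2,3-dihydro-1,4-benzodioxin-6-yl}methanol | c1ccccc1COC[C@H]1Oc2c(OC)cc(CO)cc2O[C@@H]1c1ccc(OCc2ccccc2)c(OC)c1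
F6 | step 8 | (2R,3R)-3-[4-(benzyloxy)-3-methoxyphenyl]-2-[(benzyloxy)methyl]-8-methoxy-2,3-dihydro-1,4-benzodioxine-6-carbaldehyde | c1ccccc1COC[C@H]1Oc2c(OC)cc(C=O)cc2O[C@@H]1c1ccc(OCc2ccccc2)c(OC)c1
F7 | step 8 | (E)-1-[2,4-bis(benzyloxy)-6-hydroxyphenyl]-3-{(2R,3R)-3-[4-(benzyloxy)-3-methoxyphenyl]-2-[(benzyloxy)methyl]-8-methoxy-2,3-dihydro-1,4-benzodioxin-6-yl}prop-2-en-1-one | c1ccccc1COC[C@H]1Oc2c(OC)cc(/C=C/C(=O)c3c(O)cc(OCc4ccccc4)cc3OCc3ccccc3)cc2O[C@@H]1c1ccc(OCc2ccccc2)c(OC)c1
F8 | step 2 | [4-(benzyloxy)-3-methoxyphenyl]methanol | COc1cc(CO)ccc1OCc1ccccc1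
F9 | step 2 | methyl 4-{[4-(benzyloxy)-3-methoxybenzyl]oxy}-3-hydroxy-5-methoxybenzoate | COC(=O)c1cc(O)c(OCc2ccc(OCc3ccccc3)c(OC)c2)c(OC)c1
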